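What share of its substrate would the north-west run hold as product at 240 min, and how did the opening rate go with each charge?

| setting | north-east | north | south | north-west |
|---|---|---|---|---|
| substrate | 0.400 M | 1.20 M | 0.400 M | 0.400 M |
| free catalyst | 0.00800 M | 0.00800 M | 0.0120 M | 0.00800 M |
| time |  |  |  | 240 min |

| north-east run: time / min | north-east run: [product] / M | north run: time / min | north run: [product] / M | south run: time / min | south run: [product] / M |
|---|---|---|---|---|---|
| 19 | 0.0499 | 19 | 0.1300 | 19 | 0.0661 |
| 38 | 0.0686 | 38 | 0.1803 | 38 | 0.0773 |
| 57 | 0.0756 | 57 | 0.1978 | 57 | 0.0810 |
| 76 | 0.0778 | 76 | 0.2074 | 76 | 0.0815 |
| 95 | 0.0793 | 95 | 0.2121 | 95 | 0.0815 |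

(each reading ± 0.001 M)

- how the opening rate goes with [free catalyst] round the charge of the north-east run: the exponent of the rate at two percent of substrate gone to product
- how the opening rate goes with [substrate] round the charge of the north-east run: the exponent of the rate at two percent of substrate gone to product (one fixed amount of product, the same in the runs compared)
- product in the north-west run at 240 min, as a share of the substrate charged

- Overall: substrate -> product, with free catalyst as catalyst.
- Constant volume, constant temperature.
- Bound and free are read together.
- An order is taken over about fifteen percent of the charge, up and down.

I carried one quantity: the ceiling share, the last south [product] over the south substrate charge, 20.4%, which I took for the equilibrium conversion. I took it from the south run because that run started with more free catalyst than the north-east run (0.0120 M against 0.00800 M) and read 0.0815 M at 76 min and 0.0815 M at 95 min. The north-west run has the charges of the north-east run, so the ceiling share gave it [product] = 0.0815 M. The north-east run lay 0.0316 M below this at 19 min and 0.00220 M below at 95 min, and the north-west run goes 145 min beyond that last reading. I therefore committed to 20.4%.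

The forecast gave 1.2 and 1.05 for the orders and 20.2% for the north-west run, on the ground that “1.5× the catalyst gives the same plateau, only sooner”. The flask gave 1.3, 0.97 and 20.4%, and the forecast stood inside its margins.

    free catalyst + substrate ⇌ catalyst-substrate complex, settled at all times (0.3920 M⁻¹)
    catalyst-substrate complex ⇌ product + free catalyst (5.244 min⁻¹, 7.860 M⁻¹ min⁻¹)
    free catalyst + impurity → spent catalyst
    free catalyst + product → spent catalyst + product (0.2202 M⁻¹ min⁻¹)

The north-west run held 20.4% of its substrate as product at 240 min, level with the ceiling share of 20.4%. The step from free catalyst + product to spent catalyst + product makes no difference to that figure. Put on the north run, the ceiling share gives [product] = 0.244 M, but that run read 0.2121 M at 95 min, lower by 0.0319 M.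

(The data are calculated with made-up constants; the scatter is artificial.)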